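The rate constants are unknown, so two chemists argue from the charges and the runs.

common to all: starting material 0.30 M (fed, over 15 s); catalyst 45 mM

| run | reagent | second substrate | remark | time |
|---|---|---|---|---|
| east | 0.30 M | 0.30 M | run made earlier; the fed solution adds 0.10 times the starting volume |  |
| south | 0.30 M | 1.2 M | run made earlier; the fed solution adds 0.10 times the starting volume |  |
| west | 0.45 M | 0.60 M | run made earlier; the fed solution adds 0.10 times the starting volume |  |
| flask | 0.300 M | 0.600 M | the fed solution adds 0.10 times the starting volume | 30 min |

| run | time / min | target / % | starting material / % |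
|---|---|---|---|
| east | 0.333 | 24.2 | 68.2 |
| east | 0.667 | 29.6 | 60.8 |
| east | 1.33 | 30.7 | 57.7 |
| east | 2.50 | 32.4 | 55.0 |
| east | 6.00 | 31.0 | 55.7 |
| east | 12.0 | 33.4 | 56.5 |
| east | 25.0 | 28.4 | 58.0 |
| south | 0.333 | 2.4 | 92.8 |
| south | 0.667 | 5.2 | 94.5 |
| south | 1.33 | 3.7 | 91.4 |
| south | 2.50 | 4.8 | 93.6 |
| south | 6.00 | 4.7 | 93.8 |
| south | 12.0 | 5.7 | 94.5 |
| south | 25.0 | 2.5 | 94.7 |
| west | 0.333 | 22.8 | 69.9 |
| west | 0.833 | 26.8 | 65.3 |
| west | 2.50 | 26.2 | 67.1 |
| west | 8.00 | 23.5 | 63.9 |
| west | 25.0 | 22.6 | 65.0 |

(readings scatter by 1 percentage point)

- the best time, 30 min at the latest, for target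
- the amount of target, in percent of the starting material charged, at that time

- charges are per starting volume, the dose included; the dosed solution carries all of it
- the numbers in the tables scatter with a standard deviation of 1 percentage point

Both count turnovers. Take one reagent per catalyst turnover: the flask's reagent pays for 6.67 turnovers. The dispute is who gets them.

Mara says reagent divides as the charges do. Starting material is a third of the flask's substrate, so conversion is 33.3 %. The east run, averaged from 2.50 min on, shows 43.7 % converted and target at 0.716 of that. Mara therefore expects 23.9 % target.

Ben made the forecast: 14 % at 3 min. His ground is that “More second substrate strongly suppresses conversion”. The south run shows 5.85 % converted, less than the 20.0 % of Mara's rule.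

My own count assumes the reagent is spent when the readings stall. Let w be reagent taken by starting material over reagent taken by second substrate. East gives 0.776 and south 0.0621. So, between these two runs, w falls as second substrate to the power n = 1.82, steeper than the power one of Mara's rule. The flask then has 0.220, the reagent split, reagent to starting material over reagent to second substrate. That means 18.0 % conversion and 12.9 % target, slightly under the forecast.

The flask gives 15.1 % at 1.22 min. Ben's amount holds, but his time is 2.46 times too late. Mara's rule gives 50.0 % for the east run, with equal charges, against the 43.7 % read there.

    starting material + reagent + catalyst → catalyst + target (k = 9.61 M⁻² s⁻¹)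
    starting material + reagent → uncatalysed product (k = 0.0980 M⁻¹ s⁻¹)
    target → over-reaction product (k = 5.99 × 10⁻⁵ s⁻¹)
    second substrate + reagent + catalyst → catalyst + second product (k = 8.51 M⁻² s⁻¹)
    catalyst ⇌ dormant form (K = 3.70, k = 0.0382 s⁻¹)

At 30.0 min the flask's split stands at 0.257, close to 0.220. The flask's reagent is the limiting reagent, with 0 % left then. The largest single effect on the flask's best target comes from the catalysed turning of second substrate and reagent into second product: without that step, the best target is 61.2 % instead of 15.1 %.

With 1.5 M of second substrate, the split gives w = 0.0414, so 3.97 % conversion and 2.85 % target. That neighbour keeps 96.0 % of its starting material and peaks at 3.10 % target.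

The earlier runs and the new flask are calculated for substances that don't exist, and the scatter is random.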